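## The problem

Verbenachalcone (21) consists of two dihydrochalcone units, each a 2,4-dihydroxyphenyl ketone (ring A) tied by a CH2–CH2 link to a second arene, and the two are joined by a diaryl ether between C4 of ring B and C3' of ring B'. The molecule has no stereocentre, so nothing has to be set or relayed; the task is one of connectivity and of telling two nearly identical halves apart. The ether oxygen has an oxygen substituent ortho to it on both rings, the C3 methoxy group on ring B and the C4' hydroxyl on ring B', so both ether carbons are hindered and electron-rich, the least favourable case for an Ullmann- or Buchwald-type C–O coupling or for nucleophilic aromatic substitution. Rings B and B' differ only in OMe versus OH, so the halves must enter as distinct, differently masked pieces and no step may cleave an aryl methyl ether. The free resorcinol ketones are acidic and easily oxidised, a chalcone with a free 2'-hydroxyl closes to a flavanone, and an aryl ketone can be over-reduced when the chain is saturated, so the phenols are best carried as ethers that fall off in the last step. The feature that invites a ring synthesis is the pattern of ring B': the hydroxyl carbon C4' is para to the chain carbon C1', as C3 and C6 are in a 3-oxy-2-pyrone-6-carboxylate, and the two carbons between them on one side, C3' with its aryloxy group and C2' with hydrogen, correspond to the two carbons of an aryl ethynyl ether. If ring B' is assembled from these two pieces, the ether oxygen arrives already bonded to an sp carbon and the hindered aryl–oxygen bond never has to be formed on an arene.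

## Retrosynthesis

**21 to 20.** No skeletal bond is cut in the first move. The two saturated links of 21 are written as the (E)-enones of bis-chalcone 20 and all five phenols as benzyl ethers, so that one hydrogenation over Pd/C saturates the chains and frees the phenols. Carrying saturated chains through the route would demand an acyl–alkyl bond construction at each end, whereas the enone comes from the most reliable C=C-forming reaction of an aryl methyl ketone. Compound 20 is no smaller, but every reactive group in it is masked and it is one operation from the target. The forward step must stop after C=C saturation and O-debenzylation and leave both aryl ketones untouched.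

**20 to 17 and 19.** Both Cα=Cβ bonds of 20 are cut in the aldol sense, giving dialdehyde 17 and two molecules of ketone 19. Cutting here, and not at the aryl–carbonyl or carbonyl–CH2 bonds, keeps each resorcinol ring together with its acyl group, so that it can be bought as 18. It also exploits the identity of the two chains, since one twofold condensation serves both. Compound 17 has two rings instead of four. The forward reaction asks little: the aldehydes cannot enolise, 19 has a single enolisable position, and its 2-O-benzyl group keeps the chalcone from closing to a flavanone.

**17 to 14.** The two formyl groups of 17 are traced to different precursors in benzoate 14, a methyl ester on ring B' and a cyclic acetal on ring B. This is a change of oxidation level only, passing through alcohol 15 and hydroxy aldehyde 16. The difference is imposed by what precedes: the ring B' carbon is born as the carboxylate of a pyrone, and the ring B aldehyde has to be masked against an organolithium reagent. Forward, a hydride reduction with acidic work-up and a benzylic oxidation are needed, both routine.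

**14 to 4 and 12 (key disconnection).** Here ring B' itself is taken apart. The C1'–C2' and C3'–C4' bonds of 14 are cut and a carboxylate bridge is restored between C1' and C4', which leads through bicyclic lactone 13 to pyrone 4 and aryl ethynyl ether 12. The neighbouring cut, at the C3'–O or C4–O bond of the diaryl ether, would require a C–O coupling at a carbon flanked by an ortho oxygen on each ring. The cycloaddition cut avoids this, because the ether oxygen is already bonded to the alkyne carbon that becomes C3'. The cut also halves the molecule into a six-carbon heterocycle and a vanillin-derived alkyne, each three steps from a commodity chemical. The forward reaction must be regioselective, with the alkyne terminus bonding to C6 of 4 and the oxygen-bearing carbon to C3, and it must outrun the decomposition of the ynol ether.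

**4 to 1.** The benzyl ether and the methyl ester of 4 are removed to give hydroxy pyrone 3 and, before it, acetoxy pyrone salt 2. All six carbons of 2, its C3 oxygen and its carboxyl group map onto galactaric acid 1, from which the ring arises by lactonisation and twofold β-elimination. No other six-carbon precursor offers the 3-oxy-6-carboxy pattern so directly. The forward steps are a known dehydrative cyclisation of a hexaric acid, an acidic methanolysis and an O-alkylation.

**12 to 5 and 6.** The terminal C–H of 12 is traced through lithium acetylide 11 and chloroalkyne 10 to the (E)-1,2-dichlorovinyl ether 9, whose acetal is removed to give aldehyde 8. Cutting the O–vinyl bond of 8 gives vanillin 5 and trichloroethylene 6, the latter acting through dichloroacetylene 7. This is preferred to a metal-catalysed O-alkynylation of the phenol because it needs no catalyst and takes the two-carbon unit from a bulk chemical. The vinyl ether is made before the acetal because the acetal of free phenol 5 would be too labile to handle, and the acetal must be in place before the organolithium step.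

**19 to 18.** Ketone 19 is the bis(benzyl ether) of commercial 2,4-dihydroxyacetophenone 18; cutting the two O–benzyl bonds is the whole of this branch.

## Roads not taken

Alternative 1: ring B by keto ester–enal annulation with late aromatisation.
- **Cut:** the methoxy-bearing ring B is opened at C1–C2 and C4–C5.
- **Forward key step:** under pyrrolidine/benzoic acid catalysis, the active methylene of keto ester A2, which is tert-butyl 4-[2-(benzyloxy)-5-(3-methoxy-3-oxopropyl)phenoxy]-3-oxobutanoate, adds to the β-carbon of enal A3, which is methyl (E)-6-oxohex-4-enoate. The aryloxy-bearing γ-carbon of A2 then condenses on the aldehyde of A3 and closes the ring as cyclohexenone A1.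
- **Merits:** the ether oxygen is attached by simple O-alkylation of a phenol with a haloacetoacetate. The regiochemistry of ring B is fixed by which carbon is the Michael donor and which the aldol donor, and the cascade is of a well-established type. In precedent and in regiochemical security this road is better than the chosen one.
- **Weak points:** A1 is only at the cyclohexenone level. Ester cleavage with decarboxylation, dehydrogenation to the phenol in the presence of electron-rich arenes and benzyl ethers, and O-methylation are all needed before ring B exists. Both propanoate chains must then be turned into aryl ketones by two separate acylations of a protected resorcinol. A2 also presupposes a ring B' already carrying its chain and a differentiated catechol, and A3 is a polymerisation-prone enal that has to be made.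
- **Comparison:** the chosen plan reaches the arene directly, because loss of the lactone bridge aromatises ring B' in the same operation. It completes both chains by one twofold condensation with a commodity ketone and one hydrogenation. Its end game is therefore shorter and more convergent, at the price of a less certain key step.

Alternative 2: both resorcinol rings by twofold ynone benzannulation.
- **Cut:** in each ring A the C1–C2 and C5–C6 bonds are cut.
- **Forward key step:** bis-ynone A5 reacts twice with diene A6, which is 1-methoxy-1,3-bis(trimethylsilyloxy)buta-1,3-diene. Acidic work-up with loss of the acetal methoxy group aromatises both adducts to the mono-benzyl ether A4.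
- **Merits:** the polarity of A6 and of the ynones in A5 is matched, so the 2,4-dioxygenation pattern is secure, more secure than the orientation in the chosen key step. A4 is one hydrogenolysis from the target. No protecting groups are needed on ring A and no enone has to be reduced.
- **Weak points:** the key step builds the two rings that can be bought for almost nothing as an acetophenone. The diaryl ether, the real difficulty, must still be made beforehand by a hindered C–O coupling. A5 carries two terminal ynones, which are base- and nucleophile-sensitive and prone to polymerise, and A6 is moisture-sensitive and has to react cleanly twice on one molecule.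
- **Comparison:** the chosen plan spends its ring synthesis on ring B', where no cheap building block with the ether in place exists, and takes ring A from commercial 18. Against the better-precedented cycloaddition of this alternative it sets the removal of the C–O coupling.

Alternative 3: twofold nickel-catalysed decarboxylative acylation.
- **Cut:** both carbonyl–CH2 bonds are cut.
- **Forward key step:** with NiCl2(dme), 4,4'-di-tert-butyl-2,2'-bipyridine and zinc powder, the bis(N-hydroxyphthalimide ester) A8 releases two 2-arylethyl radicals. These are acylated by two molecules of thioester A9 to give pentabenzyl verbenachalcone A7.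
- **Merits:** the reaction type is known and mild. The ketone arrives at the right oxidation level with the chain already saturated, so no chalcone is formed and the risk of over-reducing a ketone during alkene hydrogenation disappears. In that respect it is better than the chosen end game.
- **Weak points:** two primary-radical couplings must succeed on the same molecule, each competing with reduction and dimerisation. A9 is an ortho-substituted, electron-rich acyl donor. A8 has to be made from diacid A10, so the ether again has to be formed by coupling and two chains homologated and activated first.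
- **Comparison:** the chosen plan answers with a twofold Claisen–Schmidt condensation that needs no activation steps, and it solves the ether without any aryl C–O bond formation. It shares the final hydrogenolysis with this alternative.

Key step: step 7

Assumption: ring B is numbered with C1 at the chain, C3 at OMe and C4 at the ether oxygen, ring B' with C1' at the chain, C3' at the ether oxygen and C4' at OH; reagents that deliver only protecting groups, hydride or base are taken as commercial and carry no compound number.

## Route

Step 1
Reactants: 1 galactaric acid
Product: 2 sodium 3-(acetyloxy)-2-oxo-2H-pyran-6-carboxylate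
Conditions: Ac2O, NaOAc, 100 °C
Reagents that add atoms: acetic anhydride, CC(=O)OC(C)=O; sodium acetate, CC(=O)[O-].[Na+]
Why: Acetylation, lactonisation and two base-induced β-eliminations of acetic acid should convert the hexaric acid into the 3-acetoxy-2-pyrone-6-carboxylate, a known dehydrative cyclisation of aldaric acids; the salt should separate from the mixture and all four stereocentres of 1 are lost.

Step 2
Reactants: 2 sodium 3-(acetyloxy)-2-oxo-2H-pyran-6-carboxylate
Product: 3 methyl 3-hydroxy-2-oxo-2H-pyran-6-carboxylate
Conditions: HCl, MeOH, reflux
Reagents that add atoms: methanol, CO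
Why: Fischer esterification of the liberated acid and acid-catalysed transesterification of the enol acetate should occur together; 2-pyrone carboxylic acids are known to tolerate acidic methanol.

Step 3
Reactants: 3 methyl 3-hydroxy-2-oxo-2H-pyran-6-carboxylate
Product: 4 methyl 3-(benzyloxy)-2-oxo-2H-pyran-6-carboxylate
Conditions: BnBr, K2CO3, acetone, 50 °C
Reagents that add atoms: benzyl bromide, BrCc1ccccc1
Why: Williamson O-alkylation of the acidic enolic hydroxyl; anhydrous carbonate is mild enough to leave the pyrone ring closed.

Step 4
Reactants: 5 vanillin; 6 trichloroethylene
Product: 8 4-{[(E)-1,2-dichloroethenyl]oxy}-3-methoxybenzaldehyde, via dichloroacetylene 7 (not isolated)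
Conditions: K2CO3, DMF, 70 °C
Reagents that add atoms: none
Why: Carbonate eliminates HCl from 6 and the phenoxide adds in anti fashion to the dichloroacetylene so formed, the standard preparation of aryl (E)-1,2-dichlorovinyl ethers; the aldehyde is a spectator.

Step 5
Reactants: 8 4-{[(E)-1,2-dichloroethenyl]oxy}-3-methoxybenzaldehyde
Product: 9 2-(4-{[(E)-1,2-dichloroethenyl]oxy}-3-methoxyphenyl)-1,3-dioxolane
Conditions: HOCH2CH2OH, PPTS (cat.), toluene, reflux, Dean–Stark
Reagents that add atoms: ethylene glycol, OCCO
Why: Acid-catalysed acetalisation with azeotropic removal of water; the electron-poor dichlorovinyl ether is not protonated by the weak acid and keeps its geometry.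

Step 6
Reactants: 9 2-(4-{[(E)-1,2-dichloroethenyl]oxy}-3-methoxyphenyl)-1,3-dioxolane
Product: 12 2-[4-(ethynyloxy)-3-methoxyphenyl]-1,3-dioxolane, via chloroethynyl ether 10 (not isolated), via lithium acetylide 11 (not isolated)
Conditions: n-BuLi (2.2 equiv), THF, −78 to −40 °C; then H2O, −78 °C
Reagents that add atoms: none
Why: Deprotonation and loss of LiCl give chloroalkyne 10, chlorine–lithium exchange gives acetylide 11 and protonation gives the terminal ynol ether, the established route from dichlorovinyl ethers; the dioxolane shields the aldehyde, and 12 should be filtered through basic alumina and used at once.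

Step 7
Reactants: 4 methyl 3-(benzyloxy)-2-oxo-2H-pyran-6-carboxylate; 12 2-[4-(ethynyloxy)-3-methoxyphenyl]-1,3-dioxolane
Product: 14 methyl 4-(benzyloxy)-3-[4-(1,3-dioxolan-2-yl)-2-methoxyphenoxy]benzoate, via bicyclic lactone 13 (not isolated)
Conditions: 4 (1.5 equiv), 12 added over several hours, BHT (cat.), toluene, 110 °C, sealed vessel
Reagents that add atoms: none
Why: Proposed new method: pyrone 4, whose diene is made electron-poor by the lactone carbonyl and the C6 ester, should undergo an inverse-electron-demand Diels–Alder reaction with the electron-rich aryl ynol ether 12, the closest known reaction type being the thermal cycloaddition of 2-pyrone carboxylates (coumalates, 3-carbomethoxy-2-pyrone) with alkoxyalkynes, ynamines and ketene acetals, which ends in benzoates after loss of CO2; a 3-alkoxy-2-pyrone-6-carboxylate has not been paired with an aryl ethynyl ether. The cycloaddition should be concerted but asynchronous: the nucleophilic terminal carbon of 12 bonds ahead to pyrone C6 (the C1'–C2' bond), the position at which 2-pyrones accept nucleophiles because the developing charge runs through C5 and C3 into the lactone carbonyl, and the oxygen-bearing alkyne carbon, which carries the developing positive charge, closes on C3 (the C3'–C4' bond). Ring B' is thus closed by an intermolecular [4+2] cycloaddition that gives the 2-oxabicyclo[2.2.2]octadienone 13, and at 110 °C this bridged lactone should expel CO2 by retro-[4+2] and leave benzoate 14. The two bridgehead stereocentres of 13 arise as a racemate and vanish with the CO2, so nothing stereochemical has to be controlled. The one selectivity needed is the orientation of the alkyne: it rests on the strong polarisation of the ynol ether and on the lactone-conjugated, ring-oxygen-bearing C6 terminus, but the C6 ester and the C3 benzyloxy group polarise the diene in the opposite sense, so the preference is a reasoned expectation and not a certainty. Slow addition of 12 to an excess of 4 keeps the labile ynol ether dilute, BHT suppresses its radical oligomerisation, and acid-free conditions protect both the ynol ether and the dioxolane.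

Step 8
Reactants: 14 methyl 4-(benzyloxy)-3-[4-(1,3-dioxolan-2-yl)-2-methoxyphenoxy]benzoate
Product: 16 4-[2-(benzyloxy)-5-(hydroxymethyl)phenoxy]-3-methoxybenzaldehyde, via acetal alcohol 15 (not isolated)
Conditions: LiAlH4, THF, 0 °C; then 1 M HCl, THF, 0 °C to rt
Reagents that add atoms: water, O
Why: Hydride reduction of the benzoate to the benzylic alcohol, followed by acid hydrolysis of the aryl dioxolane in the work-up; benzyl, methyl and diaryl ethers are inert to both.

Step 9
Reactants: 16 4-[2-(benzyloxy)-5-(hydroxymethyl)phenoxy]-3-methoxybenzaldehyde
Product: 17 4-(benzyloxy)-3-(4-formyl-2-methoxyphenoxy)benzaldehyde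
Conditions: MnO2 (activated, excess), CH2Cl2, rt
Reagents that add atoms: none
Why: Selective heterogeneous oxidation of an electron-rich benzylic alcohol to the aldehyde with MnO2; no over-oxidation to the acid is expected.

Step 10
Reactants: 18 2,4-dihydroxyacetophenone
Product: 19 1-[2,4-bis(benzyloxy)phenyl]ethan-1-one
Conditions: BnBr (2.5 equiv), K2CO3, KI (cat.), DMF, 80 °C
Reagents that add atoms: benzyl bromide, BrCc1ccccc1
Why: Twofold Williamson etherification; heat and excess halide are needed because the 2-hydroxyl is hydrogen-bonded to the ketone.

Step 11
Reactants: 17 4-(benzyloxy)-3-(4-formyl-2-methoxyphenoxy)benzaldehyde; 19 1-[2,4-bis(benzyloxy)phenyl]ethan-1-one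
Product: 20 (E)-3-[4-(benzyloxy)-3-(4-{(E)-3-[2,4-bis(benzyloxy)phenyl]-3-oxoprop-1-en-1-yl}-2-methoxyphenoxy)phenyl]-1-[2,4-bis(benzyloxy)phenyl]prop-2-en-1-one
Conditions: 19 (2.2 equiv), KOH (aq.), EtOH/THF, rt
Reagents that add atoms: none
Why: Twofold Claisen–Schmidt condensation between non-enolisable aldehydes and a methyl ketone; E1cB dehydration gives the thermodynamically favoured (E)-enones and the 2-O-benzyl group blocks flavanone formation.

Step 12
Reactants: 20 (E)-3-[4-(benzyloxy)-3-(4-{(E)-3-[2,4-bis(benzyloxy)phenyl]-3-oxoprop-1-en-1-yl}-2-methoxyphenoxy)phenyl]-1-[2,4-bis(benzyloxy)phenyl]prop-2-en-1-one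
Product: 21 verbenachalcone, 3-(4-hydroxy-3-{4-[3-(2,4-dihydroxyphenyl)-3-oxopropyl]-2-methoxyphenoxy}phenyl)-1-(2,4-dihydroxyphenyl)propan-1-one
Conditions: H2 (1 atm), 10% Pd/C, EtOAc/MeOH, rt
Reagents that add atoms: none
Why: Catalytic hydrogenation saturates both enone C=C bonds and hydrogenolyses all five benzyl ethers in one operation, as is usual for benzyl-protected chalcones; the electron-rich ortho-hydroxy aryl ketones should resist reduction if the reaction is stopped at the calculated uptake.

## Compound list

1 | galactaric acid | OC(=O)[C@H](O)[C@@H](O)[C@@H](O)[C@H](O)C(=O)O | starting material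
2 | sodium 3-(acetyloxy)-2-oxo-2H-pyran-6-carboxylate | CC(=O)OC1=CC=C(C(=O)[O-])OC1=O.[Na+] | intermediate
3 | methyl 3-hydroxy-2-oxo-2H-pyran-6-carboxylate | COC(=O)C1=CC=C(O)C(=O)O1 | intermediate
4 | methyl 3-(benzyloxy)-2-oxo-2H-pyran-6-carboxylate | COC(=O)C1=CC=C(OCc2ccccc2)C(=O)O1 | intermediate
5 | vanillin | COc1cc(C=O)ccc1O | starting material
6 | trichloroethylene | ClC=C(Cl)Cl | starting material
7 | dichloroacetylene (formed in the flask, not isolated) | ClC#CCl | intermediate
8 | 4-{[(E)-1,2-dichloroethenyl]oxy}-3-methoxybenzaldehyde | COc1cc(C=O)ccc1O/C(Cl)=C\Cl | intermediate
9 | 2-(4-{[(E)-1,2-dichloroethenyl]oxy}-3-methoxyphenyl)-1,3-dioxolane | COc1cc(C2OCCO2)ccc1O/C(Cl)=C\Cl | intermediate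
10 | 2-{4-[(chloroethynyl)oxy]-3-methoxyphenyl}-1,3-dioxolane (not isolated) | COc1cc(C2OCCO2)ccc1OC#CCl | intermediate
11 | {[4-(1,3-dioxolan-2-yl)-2-methoxyphenoxy]ethynyl}lithium (not isolated) | COc1cc(C2OCCO2)ccc1OC#C[Li] | intermediate
12 | 2-[4-(ethynyloxy)-3-methoxyphenyl]-1,3-dioxolane | COc1cc(C2OCCO2)ccc1OC#C | intermediate
13 | methyl 4-(benzyloxy)-5-[4-(1,3-dioxolan-2-yl)-2-methoxyphenoxy]-3-oxo-2-oxabicyclo[2.2.2]octa-5,7-diene-1-carboxylate (racemic, not isolated) | COC(=O)C12C=CC(OCc3ccccc3)(C(=O)O1)C(Oc1ccc(C3OCCO3)cc1OC)=C2 | intermediate
14 | methyl 4-(benzyloxy)-3-[4-(1,3-dioxolan-2-yl)-2-methoxyphenoxy]benzoate | COC(=O)c1ccc(OCc2ccccc2)c(Oc2ccc(C3OCCO3)cc2OC)c1 | intermediate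
15 | {4-(benzyloxy)-3-[4-(1,3-dioxolan-2-yl)-2-methoxyphenoxy]phenyl}methanol (not isolated) | COc1cc(C2OCCO2)ccc1Oc1cc(CO)ccc1OCc1ccccc1 | intermediate
16 | 4-[2-(benzyloxy)-5-(hydroxymethyl)phenoxy]-3-methoxybenzaldehyde | COc1cc(C=O)ccc1Oc1cc(CO)ccc1OCc1ccccc1 | intermediate
17 | 4-(benzyloxy)-3-(4-formyl-2-methoxyphenoxy)benzaldehyde | COc1cc(C=O)ccc1Oc1cc(C=O)ccc1OCc1ccccc1 | intermediate
18 | 2,4-dihydroxyacetophenone | CC(=O)c1ccc(O)cc1O | starting material
19 | 1-[2,4-bis(benzyloxy)phenyl]ethan-1-one | CC(=O)c1ccc(OCc2ccccc2)cc1OCc1ccccc1 | intermediate
20 | (E)-3-[4-(benzyloxy)-3-(4-{(E)-3-[2,4-bis(benzyloxy)phenyl]-3-oxoprop-1-en-1-yl}-2-methoxyphenoxy)phenyl]-1-[2,4-bis(benzyloxy)phenyl]prop-2-en-1-one | COc1cc(/C=C/C(=O)c2ccc(OCc3ccccc3)cc2OCc2ccccc2)ccc1Oc1cc(/C=C/C(=O)c2ccc(OCc3ccccc3)cc2OCc2ccccc2)ccc1OCc1ccccc1 | intermediate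
21 | verbenachalcone | COc1cc(CCC(=O)c2ccc(O)cc2O)ccc1Oc1cc(CCC(=O)c2ccc(O)cc2O)ccc1O | target

## Step count and least certain steps

Total: 12 steps. Longest linear sequence: 8 steps (steps 1, 2, 3, 7, 8, 9, 11, 12; the vanillin branch through steps 4, 5, 6 is equally long).

**Step 7 (key step, proposed new method).** Two things may go wrong.
- The ynol ether may add in the reversed orientation, because the C6 ester and the C3 benzyloxy group polarise the diene against the lactone carbonyl.
- The cycloaddition may be slower than the oligomerisation or hydration of the ynol ether, because the benzyloxy donor makes the pyrone only moderately electron-poor.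

Within the same disconnection, a mild oxophilic Lewis acid able to chelate the lactone carbonyl and the C3 oxygen would be tried first, since it should activate the lactone-conjugated terminus selectively. Eu(fod)3, europium tris(6,6,7,7,8,8,8-heptafluoro-2,2-dimethyloctane-3,5-dionate), is the candidate.

Fallback by known chemistry: the diaryl ether is made by a CuI-catalysed Ullmann coupling instead of by ring synthesis. Commercial 3-bromo-4-hydroxybenzaldehyde F1 is O-benzylated (BnBr, K2CO3, DMF) to 4-(benzyloxy)-3-bromobenzaldehyde F2. The fallback then sets out from vanillin 5, which is coupled as its phenoxide with F2 (CuI, N,N-dimethylglycine, Cs2CO3, dioxane, 100 °C). The product is dialdehyde 17, at which the route is rejoined, so that steps 1 to 9 fall away. The price is a C–O coupling between an electron-poor ortho-methoxy phenol and an ortho-alkoxy aryl bromide, which is expected to be sluggish.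

**Step 6.** The terminal aryl ethynyl ether may be lost during work-up and purification by hydration to the aryl acetate or by oligomerisation. Fallback: setting out from 9, the same treatment with n-BuLi is followed by silylation of acetylide 11 with Me3SiCl instead of protonation. This gives 2-(3-methoxy-4-{[(trimethylsilyl)ethynyl]oxy}phenyl)-1,3-dioxolane F3, which can be purified and stored. Desilylation with Bu4NF in wet THF at low temperature just before the cycloaddition returns to 12, which is then used in solution without isolation.

**Step 11.** The second condensation may stall once the mono-chalcone precipitates, and the aldehydes may be consumed by hydroxide in a Cannizzaro-type disproportionation during the long reaction time. Fallback: setting out from 17 and 19, the preformed lithium enolate of 19 (LDA, THF, −78 °C) is added to both aldehydes to give the bis(β-hydroxy ketone) 3-[4-(benzyloxy)-3-(4-{3-[2,4-bis(benzyloxy)phenyl]-1-hydroxy-3-oxopropyl}-2-methoxyphenoxy)phenyl]-1-[2,4-bis(benzyloxy)phenyl]-3-hydroxypropan-1-one F4 as a mixture of diastereomers. Acid-catalysed dehydration (TsOH, toluene, reflux) then gives 20, where the route is rejoined.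

**Step 12.** The aryl ketones may be over-reduced to benzylic alcohols or methylene groups while the last benzyl ethers are still being cleaved. Fallback: setting out from 20, the two events are separated. Conjugate reduction of both enones with catalytic [(Ph3P)CuH]6 and PhSiH3 (toluene, rt) gives pentabenzyl verbenachalcone F5. The benzyl ethers are then removed without hydrogen by BCl3 and pentamethylbenzene (CH2Cl2, −78 °C), conditions that spare the aryl methyl ether, and this arrives at target 21.

## Further compounds

F1 | step 7 | 3-bromo-4-hydroxybenzaldehyde | O=Cc1ccc(O)c(Br)c1
F2 | step 7 | 4-(benzyloxy)-3-bromobenzaldehyde | O=Cc1ccc(OCc2ccccc2)c(Br)c1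
F3 | step 6 | 2-(3-methoxy-4-{[(trimethylsilyl)ethynyl]oxy}phenyl)-1,3-dioxolane | COc1cc(C2OCCO2)ccc1OC#C[Si](C)(C)C
F4 | step 11 | 3-[4-(benzyloxy)-3-(4-{3-[2,4-bis(benzyloxy)phenyl]-1-hydroxy-3-oxopropyl}-2-methoxyphenoxy)phenyl]-1-[2,4-bis(benzyloxy)phenyl]-3-hydroxypropan-1-one (mixture of diastereomers) | COc1cc(C(O)CC(=O)c2ccc(OCc3ccccc3)cc2OCc2ccccc2)ccc1Oc1cc(C(O)CC(=O)c2ccc(OCc3ccccc3)cc2OCc2ccccc2)ccc1OCc1ccccc1
F5 | step 12 | pentabenzyl verbenachalcone | COc1cc(CCC(=O)c2ccc(OCc3ccccc3)cc2OCc2ccccc2)ccc1Oc1cc(CCC(=O)c2ccc(OCc3ccccc3)cc2OCc2ccccc2)ccc1OCc1ccccc1
A1 | alternative 1 | tert-butyl 3-[2-(benzyloxy)-5-(3-methoxy-3-oxopropyl)phenoxy]-6-(3-methoxy-3-oxopropyl)-2-oxocyclohex-3-ene-1-carboxylate (mixture of epimers) | CC(C)(C)OC(=O)C1C(CCC(=O)OC)CC=C(Oc2cc(CCC(=O)OC)ccc2OCc2ccccc2)C1=O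
A2 | alternative 1 | tert-butyl 4-[2-(benzyloxy)-5-(3-methoxy-3-oxopropyl)phenoxy]-3-oxobutanoate | CC(C)(C)OC(=O)CC(=O)COc1cc(CCC(=O)OC)ccc1OCc1ccccc1
A3 | alternative 1 | methyl (E)-6-oxohex-4-enoate | COC(=O)CC/C=C/C=O
A4 | alternative 2 | verbenachalcone benzyl ether at the ring B' phenol | COc1cc(CCC(=O)c2ccc(O)cc2O)ccc1Oc1cc(CCC(=O)c2ccc(O)cc2O)ccc1OCc1ccccc1
A5 | alternative 2 | 5-{4-(benzyloxy)-3-[2-methoxy-4-(3-oxopent-4-yn-1-yl)phenoxy]phenyl}pent-1-yn-3-one | COc1cc(CCC(=O)C#C)ccc1Oc1cc(CCC(=O)C#C)ccc1OCc1ccccc1
A6 | alternative 2 | 1-methoxy-1,3-bis(trimethylsilyloxy)buta-1,3-diene | COC(O[Si](C)(C)C)=CC(=C)O[Si](C)(C)C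
A7 | alternative 3 | pentabenzyl verbenachalcone | COc1cc(CCC(=O)c2ccc(OCc3ccccc3)cc2OCc2ccccc2)ccc1Oc1cc(CCC(=O)c2ccc(OCc3ccccc3)cc2OCc2ccccc2)ccc1OCc1ccccc1
A8 | alternative 3 | bis(1,3-dioxoisoindolin-2-yl) ester of 3-{4-(benzyloxy)-3-[4-(2-carboxyethyl)-2-methoxyphenoxy]phenyl}propanoic acid | COc1cc(CCC(=O)ON2C(=O)c3ccccc3C2=O)ccc1Oc1cc(CCC(=O)ON2C(=O)c3ccccc3C2=O)ccc1OCc1ccccc1
A9 | alternative 3 | S-(pyridin-2-yl) 2,4-bis(benzyloxy)benzenecarbothioate | O=C(Sc1ccccn1)c1ccc(OCc2ccccc2)cc1OCc1ccccc1
A10 | alternative 3 | 3-{4-(benzyloxy)-3-[4-(2-carboxyethyl)-2-methoxyphenoxy]phenyl}propanoic acid | COc1cc(CCC(=O)O)ccc1Oc1cc(CCC(=O)O)ccc1OCc1ccccc1
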